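**Plan**
- Retrosynthesis first removes the peripheral O–C bonds: O7–prenyl, O5–CH3, O8–CH3 and a 4'-O-acyl mask. It then cuts O1–C8a of ring C, next C2–C3 (enolate acylation), and last C4–C4a (aryllithium plus Weinreb amide).
- Enabling feature: O5 and O8 are para to each other on ring A, so ring A can be raised to a 1,4-quinone. In that quinone the C–H carbon C8a, flanked by C8 and C4a, is β to both the C5 carbonyl and the exocyclic C4 carbonyl, so it accepts the oxygen that becomes O1.
- Forward: rings A and B are bought as 2,5-dimethoxybenzaldehyde and vanillic acid. Ring A becomes a 1,2,4-trioxygenated aryl methoxymethyl ketone and is joined to ring B as a 1,3-diketone. Ring C closes last, on oxidation of ring A.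
- End game: double O-methylation, debenzylation at O7, O7-prenylation, release of the 4'-OH.
- Stereochemistry: the target has no stereocentre and no stereogenic double bond. The single labile centre of the diketone becomes sp2 in the key step.

Key step: step 8

Assumption: N,2-dimethoxy-N-methylacetamide is taken as a catalogue compound, and the 1,3-diketone is drawn without configuration because its central C–H centre epimerises through the enol.

**Step 1**
Reactants: 1 2,5-dimethoxybenzaldehyde
Product: 3 2,5-dimethoxyphenol, via 2,5-dimethoxyphenyl formate 2 (not isolated)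
Conditions: mCPBA, CH2Cl2, 0 °C → rt; aq NaHCO3 wash; then K2CO3 (cat.), MeOH, rt
Reagents that add atoms: mCPBA (3-chloroperoxybenzoic acid), OOC(=O)c1cccc(Cl)c1
Why: Baeyer–Villiger oxidation with a Dakin-type outcome, in which the electron-rich aryl group migrates in preference to hydride and the aryl formate should be transesterified readily by methanol.

**Step 2**
Reactants: 3 2,5-dimethoxyphenol; 4 benzyl bromide
Product: 5 2-(benzyloxy)-1,4-dimethoxybenzene
Conditions: K2CO3, DMF, rt
Reagents that add atoms: benzyl bromide 4, BrCc1ccccc1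
Why: Williamson ether synthesis of a phenoxide with a benzylic halide, which marks the future O7 apart from the two methyl ethers.

**Step 3**
Reactants: 5 2-(benzyloxy)-1,4-dimethoxybenzene
Product: 6 1-(benzyloxy)-4-bromo-2,5-dimethoxybenzene
Conditions: NBS, MeCN, 0 °C → rt
Reagents that add atoms: N-bromosuccinimide, O=C1CCC(=O)N1Br
Why: Electrophilic aromatic bromination, which in 1,2,4-trialkoxybenzenes goes to the unhindered carbon para to the 2-alkoxy group (here benzyloxy) and ortho to a methoxy group.

**Step 4**
Reactants: 6 1-(benzyloxy)-4-bromo-2,5-dimethoxybenzene; 7 N,2-dimethoxy-N-methylacetamide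
Product: 9 1-[4-(benzyloxy)-2,5-dimethoxyphenyl]-2-methoxyethan-1-one, via aryllithium 8 (not isolated)
Conditions: n-BuLi, THF, −78 °C; then 7, −78 → 0 °C; 1 M HCl
Reagents that add atoms: N,2-dimethoxy-N-methylacetamide 7, COCC(=O)N(C)OC
Why: Bromine–lithium exchange followed by Weinreb ketone synthesis; the exchange at −78 °C outruns benzylic deprotonation, the chelated tetrahedral adduct prevents over-addition, and no Lewis acid touches the benzyl or ortho-methyl ether.

**Step 5**
Reactants: 10 vanillic acid
Product: 11 3-methoxy-4-(pivaloyloxy)benzoic acid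
Conditions: pivaloyl chloride, NaOH, H2O–THF, 0 °C; then HCl
Reagents that add atoms: pivaloyl chloride, CC(C)(C)C(=O)Cl
Why: Schotten–Baumann acylation, in which the phenoxide is acylated and any mixed anhydride at the carboxylate is hydrolysed back in the aqueous base.

**Step 6**
Reactants: 11 3-methoxy-4-(pivaloyloxy)benzoic acid
Product: 12 3-methoxy-4-(pivaloyloxy)benzoyl chloride
Conditions: (COCl)2, DMF (cat.), CH2Cl2, 0 °C → rt; concentrate, use crude
Reagents that add atoms: oxalyl chloride, O=C(Cl)C(=O)Cl
Why: Acid chloride formation through the catalytic Vilsmeier-type chloroiminium species, conditions that leave an aryl pivalate untouched.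

**Step 7**
Reactants: 9 1-[4-(benzyloxy)-2,5-dimethoxyphenyl]-2-methoxyethan-1-one; 12 3-methoxy-4-(pivaloyloxy)benzoyl chloride
Product: 14 (±)-1-[4-(benzyloxy)-2,5-dimethoxyphenyl]-2-methoxy-3-[3-methoxy-4-(pivaloyloxy)phenyl]propane-1,3-dione, via lithium enolate 13 (not isolated)
Conditions: LiN(SiMe3)2 (2.2 equiv), THF, −78 °C; then 12, −78 → 0 °C; 1 M HCl
Reagents that add atoms: 3-methoxy-4-(pivaloyloxy)benzoyl chloride 12, COc1cc(C(=O)Cl)ccc1OC(=O)C(C)(C)C
Why: Claisen-type C-acylation of a lithium enolate with an aroyl chloride, the standard entry to flavone 1,3-diketones; the second equivalent of base stores the product as its diketonate, and the hindered pivalate resists attack.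

**Step 8**
Reactants: 14 (±)-1-[4-(benzyloxy)-2,5-dimethoxyphenyl]-2-methoxy-3-[3-methoxy-4-(pivaloyloxy)phenyl]propane-1,3-dione
Product: 17 7-(benzyloxy)-5,8-dihydroxy-3-methoxy-2-[3-methoxy-4-(pivaloyloxy)phenyl]-4H-chromen-4-one, via acylquinone 15 (not isolated), via flavone-5,8-quinone 16 (not isolated)
Conditions: (NH4)2Ce(NO3)6 (2 × 2.2 equiv, second portion after 15 has had time to cyclise), MeCN–H2O (3:1), 0 °C → rt; then Na2S2O4, H2O–EtOAc, rt
Reagents that add atoms: water, O
Why: Proposed new method: tetravalent cerium takes two electrons from ring A, the only ring with a para-dialkoxy pair and three donors, and water replaces both methoxy groups (oxidative demethylation, itself known) to give acylquinone 15, whose C8a–H carbon is β to the C5 quinone carbonyl and to the exocyclic C4 carbonyl. Acid-catalysed enolisation of the carbonyl next to ring B then lets the enol oxygen add to C8a in a 6-endo-trig oxa-Michael closure of ring C (the other enol tautomer draws the same bond as an oxa-6π electrocyclisation), and tautomerisation re-aromatises ring A with O1–C8a in place. Because the first-formed hydroquinone is oxidised by 15 or by the reagent, the second portion of oxidant should carry all material on to flavone-5,8-quinone 16, a known compound class that Na2S2O4 reduces to 17. The closest known reaction types are the addition of hetero-nucleophiles at C3 of 2-acyl-1,4-benzoquinones and the (NH4)2Ce(NO3)6-mediated cyclisation of 2-hydroxyaryl 2,5-dimethoxyaryl ketones to xanthones; an enol oxygen as nucleophile and a flavone as product are the untested extension. The site selectivity needed on the quinone comes from the double activation of C8a, from the 7-benzyloxy group that turns C6=C7 into a vinylogous ester, from the fact that C-attack would need a four-membered ring, and from the reversibility of addition to the C5 carbonyl, since only the C8a adduct can aromatise. Chemoselectivity of the oxidant rests on the acyl- and pivaloyloxy-deactivated ring B, the plain benzyl ether and the largely diketo form of the 2-methoxy-1,3-diketone, which also holds the enol oxygen back from ipso capture at C5 during the oxidation; no stereocentre is formed and the labile centre becomes C3 sp2.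

**Step 9**
Reactants: 17 7-(benzyloxy)-5,8-dihydroxy-3-methoxy-2-[3-methoxy-4-(pivaloyloxy)phenyl]-4H-chromen-4-one
Product: 18 7-(benzyloxy)-3,5,8-trimethoxy-2-[3-methoxy-4-(pivaloyloxy)phenyl]-4H-chromen-4-one
Conditions: Me2SO4 (excess), K2CO3 (anhydrous), acetone, reflux, Ar
Reagents that add atoms: dimethyl sulfate, COS(=O)(=O)OC
Why: Williamson-type O-methylation under the classical forcing conditions for hydrogen-bonded 5-hydroxyflavones, with argon to prevent re-oxidation of the hydroquinone and a dry, non-nucleophilic base that should spare the pivalate.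

**Step 10**
Reactants: 18 7-(benzyloxy)-3,5,8-trimethoxy-2-[3-methoxy-4-(pivaloyloxy)phenyl]-4H-chromen-4-one
Product: 19 7-hydroxy-3,5,8-trimethoxy-2-[3-methoxy-4-(pivaloyloxy)phenyl]-4H-chromen-4-one
Conditions: H2 (1 atm), Pd/C (10 wt %), EtOAc, rt
Reagents that add atoms: none
Why: Catalytic hydrogenolysis of an aryl benzyl ether, under which the tetrasubstituted C2=C3 bond of a 3-methoxyflavone and the aryl ester are normally inert.

**Step 11**
Reactants: 19 7-hydroxy-3,5,8-trimethoxy-2-[3-methoxy-4-(pivaloyloxy)phenyl]-4H-chromen-4-one; 20 prenyl bromide (1-bromo-3-methylbut-2-ene)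
Product: 21 3,5,8-trimethoxy-2-[3-methoxy-4-(pivaloyloxy)phenyl]-7-[(3-methylbut-2-en-1-yl)oxy]-4H-chromen-4-one
Conditions: K2CO3, acetone, reflux
Reagents that add atoms: prenyl bromide 20, CC(C)=CCBr
Why: Williamson ether synthesis (SN2 at the primary allylic carbon) on the only free and acidic hydroxyl, the 7-OH.

**Step 12**
Reactants: 21 3,5,8-trimethoxy-2-[3-methoxy-4-(pivaloyloxy)phenyl]-7-[(3-methylbut-2-en-1-yl)oxy]-4H-chromen-4-one
Product: 22 4'-hydroxy-3,5,8,3'-tetramethoxy-7-prenyloxyflavone
Conditions: K2CO3, MeOH, rt; then dilute HCl to pH 5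
Reagents that add atoms: none
Why: Base-mediated transesterification (methanolysis) of an aryl ester with a good phenoxide leaving group, conditions that touch neither the prenyl ether, the methyl ethers nor the chromone.

**Compound list**
1 | 2,5-dimethoxybenzaldehyde | COc1ccc(OC)c(C=O)c1 | starting material
2 | 2,5-dimethoxyphenyl formate | COc1ccc(OC)c(OC=O)c1 | intermediate (not isolated)
3 | 2,5-dimethoxyphenol | COc1ccc(OC)c(O)c1 | intermediate
4 | benzyl bromide | BrCc1ccccc1 | starting material
5 | 2-(benzyloxy)-1,4-dimethoxybenzene | COc1ccc(OC)c(OCc2ccccc2)c1 | intermediate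
6 | 1-(benzyloxy)-4-bromo-2,5-dimethoxybenzene | COc1cc(OCc2ccccc2)c(OC)cc1Br | intermediate
7 | N,2-dimethoxy-N-methylacetamide | COCC(=O)N(C)OC | starting material
8 | [4-(benzyloxy)-2,5-dimethoxyphenyl]lithium | [Li]c1cc(OC)c(OCc2ccccc2)cc1OC | intermediate (not isolated)
9 | 1-[4-(benzyloxy)-2,5-dimethoxyphenyl]-2-methoxyethan-1-one | COCC(=O)c1cc(OC)c(OCc2ccccc2)cc1OC | intermediate
10 | vanillic acid | COc1cc(C(=O)O)ccc1O | starting material
11 | 3-methoxy-4-(pivaloyloxy)benzoic acid | COc1cc(C(=O)O)ccc1OC(=O)C(C)(C)C | intermediate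
12 | 3-methoxy-4-(pivaloyloxy)benzoyl chloride | COc1cc(C(=O)Cl)ccc1OC(=O)C(C)(C)C | intermediate
13 | lithium (Z)-enolate of 9 (chelated; geometry of no consequence) | [Li+].[O-]/C(=C\OC)c1cc(OC)c(OCc2ccccc2)cc1OC | intermediate (not isolated)
14 | (±)-1-[4-(benzyloxy)-2,5-dimethoxyphenyl]-2-methoxy-3-[3-methoxy-4-(pivaloyloxy)phenyl]propane-1,3-dione (labile centre, no configuration assigned) | COc1cc(C(=O)C(OC)C(=O)c2cc(OC)c(OCc3ccccc3)cc2OC)ccc1OC(=O)C(C)(C)C | intermediate (key-step precursor)
15 | (±)-1-[4-(benzyloxy)-3,6-dioxocyclohexa-1,4-dien-1-yl]-2-methoxy-3-[3-methoxy-4-(pivaloyloxy)phenyl]propane-1,3-dione | COc1cc(C(=O)C(OC)C(=O)C2=CC(=O)C(OCc3ccccc3)=CC2=O)ccc1OC(=O)C(C)(C)C | intermediate (not isolated)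
16 | 7-(benzyloxy)-3-methoxy-2-[3-methoxy-4-(pivaloyloxy)phenyl]-4H-chromene-4,5,8-trione | COc1cc(C2=C(OC)C(=O)C3=C(O2)C(=O)C(OCc4ccccc4)=CC3=O)ccc1OC(=O)C(C)(C)C | intermediate (not isolated)
17 | 7-(benzyloxy)-5,8-dihydroxy-3-methoxy-2-[3-methoxy-4-(pivaloyloxy)phenyl]-4H-chromen-4-one | COc1cc(-c2oc3c(O)c(OCc4ccccc4)cc(O)c3c(=O)c2OC)ccc1OC(=O)C(C)(C)C | intermediate (key-step product)
18 | 7-(benzyloxy)-3,5,8-trimethoxy-2-[3-methoxy-4-(pivaloyloxy)phenyl]-4H-chromen-4-one | COc1cc(-c2oc3c(OC)c(OCc4ccccc4)cc(OC)c3c(=O)c2OC)ccc1OC(=O)C(C)(C)C | intermediate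
19 | 7-hydroxy-3,5,8-trimethoxy-2-[3-methoxy-4-(pivaloyloxy)phenyl]-4H-chromen-4-one | COc1cc(-c2oc3c(OC)c(O)cc(OC)c3c(=O)c2OC)ccc1OC(=O)C(C)(C)C | intermediate
20 | prenyl bromide (1-bromo-3-methylbut-2-ene) | CC(C)=CCBr | starting material
21 | 3,5,8-trimethoxy-2-[3-methoxy-4-(pivaloyloxy)phenyl]-7-[(3-methylbut-2-en-1-yl)oxy]-4H-chromen-4-one | COc1cc(-c2oc3c(OC)c(OCC=C(C)C)cc(OC)c3c(=O)c2OC)ccc1OC(=O)C(C)(C)C | intermediate
22 | 4'-hydroxy-3,5,8,3'-tetramethoxy-7-prenyloxyflavone | COc1cc(-c2oc3c(OC)c(OCC=C(C)C)cc(OC)c3c(=O)c2OC)ccc1O | target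

Total step count: 12.
Longest linear sequence: 10 (steps 1–4 and 7–12); steps 5 and 6 form the ring B branch.

**Steps most likely to fail**

1. **Step 8 (new method).**
   - Enolisation may lag behind hydration of the quinone at C8a.
   - Tetravalent cerium may oxidise the enol by single-electron transfer.
   - The enol oxygen may be captured ipso at the methoxy-bearing C5 while ring A is being oxidised, so that the ring closes on the wrong ortho position.
   - Ring A radical cations may dimerise.
   - Fallback, all known chemistry, sets out from 9 (with 12) and returns at 18, bypassing steps 7–9. Oxidative demethylation of 9 with (NH4)2Ce(NO3)6 in aqueous MeCN gives 2-(benzyloxy)-5-(methoxyacetyl)-1,4-benzoquinone F1. Dry HCl in Et2O–CH2Cl2 adds chloride at the same doubly activated carbon (hydrochlorination of acylquinones) to give 1-[4-(benzyloxy)-2-chloro-3,6-dihydroxyphenyl]-2-methoxyethan-1-one F2. Me2SO4 and K2CO3 in acetone give 1-[4-(benzyloxy)-2-chloro-3,6-dimethoxyphenyl]-2-methoxyethan-1-one F3. Enolate acylation with 12, as in step 7, gives 1-[4-(benzyloxy)-2-chloro-3,6-dimethoxyphenyl]-2-methoxy-3-[3-methoxy-4-(pivaloyloxy)phenyl]propane-1,3-dione F4. Intramolecular O-arylation of its enolate (K2CO3, DMF, heat, with catalytic CuI if needed), the established chromone synthesis from 1-(2-haloaryl)-1,3-diketones, then forms O1–C8a and delivers 18.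

2. **Step 7.**
   - O-acylation of the enolate, a second acylation of the product, or acyl transfer from the pivalate may compete with C-acylation.
   - Fallback sets out from 9 and returns at 14. It changes the bond formation to an aldol addition at the alcohol oxidation level. Vanillin and pivaloyl chloride (Et3N, CH2Cl2) give 4-formyl-2-methoxyphenyl pivalate F5. Enolate 13 adds to it at −78 °C to give 1-[4-(benzyloxy)-2,5-dimethoxyphenyl]-3-hydroxy-2-methoxy-3-[3-methoxy-4-(pivaloyloxy)phenyl]propan-1-one F6 as a mixture of racemic diastereomers. Dess–Martin periodinane in CH2Cl2 oxidises the carbinol to 14, which makes the diastereomer mixture irrelevant.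

3. **Step 9.**
   - Alkylation of the hydrogen-bonded 5-hydroxyl may stall.
   - The hydroquinone anion may be re-oxidised by traces of air.
   - Prolonged heating with base may strip the pivaloyl group, after which the 4'-oxygen would be methylated irreversibly.
   - Fallback sets out from 17 and returns at 18. It replaces the one-pot double alkylation by two chemically different methylations. Me3SiCHN2 in toluene–MeOH at rt, a base-free diazoalkane methylation that leaves chelated hydroxyls alone, gives 7-(benzyloxy)-5-hydroxy-3,8-dimethoxy-2-[3-methoxy-4-(pivaloyloxy)phenyl]-4H-chromen-4-one F7, which is no longer a hydroquinone. Its single chelated hydroxyl is then deprotonated irreversibly with NaH in DMF at 0 °C and quenched with MeI to give 18.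

**Further compounds**
F1 | step 8 | 2-(benzyloxy)-5-(methoxyacetyl)-1,4-benzoquinone | COCC(=O)C1=CC(=O)C(OCc2ccccc2)=CC1=O
F2 | step 8 | 1-[4-(benzyloxy)-2-chloro-3,6-dihydroxyphenyl]-2-methoxyethan-1-one | COCC(=O)c1c(Cl)c(O)c(OCc2ccccc2)cc1O
F3 | step 8 | 1-[4-(benzyloxy)-2-chloro-3,6-dimethoxyphenyl]-2-methoxyethan-1-one | COCC(=O)c1c(Cl)c(OC)c(OCc2ccccc2)cc1OC
F4 | step 8 | 1-[4-(benzyloxy)-2-chloro-3,6-dimethoxyphenyl]-2-methoxy-3-[3-methoxy-4-(pivaloyloxy)phenyl]propane-1,3-dione | COc1cc(C(=O)C(OC)C(=O)c2c(Cl)c(OC)c(OCc3ccccc3)cc2OC)ccc1OC(=O)C(C)(C)C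
F5 | step 7 | 4-formyl-2-methoxyphenyl pivalate | COc1cc(C=O)ccc1OC(=O)C(C)(C)C
F6 | step 7 | 1-[4-(benzyloxy)-2,5-dimethoxyphenyl]-3-hydroxy-2-methoxy-3-[3-methoxy-4-(pivaloyloxy)phenyl]propan-1-one (racemic syn/anti mixture, no configuration assigned) | COc1cc(C(O)C(OC)C(=O)c2cc(OC)c(OCc3ccccc3)cc2OC)ccc1OC(=O)C(C)(C)C
F7 | step 9 | 7-(benzyloxy)-5-hydroxy-3,8-dimethoxy-2-[3-methoxy-4-(pivaloyloxy)phenyl]-4H-chromen-4-one | COc1cc(-c2oc3c(OC)c(OCc4ccccc4)cc(O)c3c(=O)c2OC)ccc1OC(=O)C(C)(C)C
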